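**Retrosynthetic overview**
1. Target 11 ⇐ tris-MOM chalcone 10 by one global acetal cleavage.
2. Key disconnection, ring A aryl–C(=O) bond: a cinnamoyl anion donor (α,β-unsaturated acylzirconocene chloride 9) plus aryl iodide 7. Both carbons are electrophilic in their ordinary reagents, so the acyl carbon is used with reversed polarity.
3. 9 ⇐ CO + (E)-alkenylzirconocene 8 ⇐ terminal alkyne 5; the syn hydrozirconation fixes the E alkene.
4. 5 ⇐ aldehyde 4 (one-carbon homologation) ⇐ 4-hydroxybenzaldehyde + two prenyl bromide; 7 ⇐ 4-iodoresorcinol.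
5. No ring is formed: ring B is bought as 4-hydroxybenzaldehyde and ring A as 4-iodoresorcinol.

Assumption: the target has no stereocentre, so "single enantiomer" is read as the single (E)-alkene isomer drawn.

**Step 1**
Reactants: 1 4-hydroxybenzaldehyde; 2 prenyl bromide (1-bromo-3-methylbut-2-ene)
Product: 3 4-hydroxy-3,5-bis(3-methylbut-2-en-1-yl)benzaldehyde
Conditions: KOH (2.5 equiv), H2O, prenyl bromide (2.5 equiv), rt, 48 h; mono-prenyl aldehyde recycled
Reagents that add atoms: prenyl bromide (compound 2), CC(C)=CCBr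
Why: Ortho C-alkylation of an ambident phenoxide: in water the phenoxide oxygen is hydrogen-bonded, so the allylic bromide is attacked (SN2) by the two free ortho carbons in turn, the para position being blocked by the formyl group, and the linear 3,5-diprenyl phenol results after rearomatisation.

**Step 2**
Reactants: 3 4-hydroxy-3,5-bis(3-methylbut-2-en-1-yl)benzaldehyde
Product: 4 4-(methoxymethoxy)-3,5-bis(3-methylbut-2-en-1-yl)benzaldehyde
Conditions: NaH (1.2 equiv), MOMCl (1.3 equiv), DMF, 0 °C to rt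
Reagents that add atoms: chloromethyl methyl ether (MOMCl), COCCl
Why: Williamson-type O-alkylation: the sodium phenoxide is alkylated on oxygen by the hard, reactive α-chloro ether to give the MOM acetal, and the non-enolisable aldehyde is untouched.

**Step 3**
Reactants: 4 4-(methoxymethoxy)-3,5-bis(3-methylbut-2-en-1-yl)benzaldehyde
Product: 5 5-ethynyl-2-(methoxymethoxy)-1,3-bis(3-methylbut-2-en-1-yl)benzene
Conditions: dimethyl (1-diazo-2-oxopropyl)phosphonate (1.3 equiv), K2CO3 (2 equiv), MeOH, rt, 12 h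
Reagents that add atoms: dimethyl (1-diazo-2-oxopropyl)phosphonate (Ohira–Bestmann reagent), CC(=O)C(=[N+]=[N-])P(=O)(OC)OC
Why: Seyferth–Gilbert homologation in the Ohira–Bestmann variant: methoxide removes the acetyl group of the reagent, the diazomethylphosphonate anion adds to the aldehyde, Horner–Wadsworth–Emmons-type elimination gives a diazoalkene, and loss of N2 with a 1,2-hydride shift gives the terminal alkyne without touching the MOM ether or the prenyl groups.

**Step 4**
Reactants: 6 4-iodoresorcinol (4-iodobenzene-1,3-diol)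
Product: 7 1-iodo-2,4-bis(methoxymethoxy)benzene
Conditions: NaH (2.5 equiv), MOMCl (2.5 equiv), DMF, 0 °C to rt
Reagents that add atoms: chloromethyl methyl ether (MOMCl), COCCl
Why: Double Williamson-type O-alkylation of the resorcinol bis-phenoxide masks both acidic OH groups before the organometallic step, and the C–I bond is inert to NaH at this temperature.

**Step 5**
Reactants: 5 5-ethynyl-2-(methoxymethoxy)-1,3-bis(3-methylbut-2-en-1-yl)benzene; 7 1-iodo-2,4-bis(methoxymethoxy)benzene
Product: 10 (E)-1-[2,4-bis(methoxymethoxy)phenyl]-3-[4-(methoxymethoxy)-3,5-bis(3-methylbut-2-en-1-yl)phenyl]prop-2-en-1-one, via (E)-alkenylzirconocene chloride 8 (not isolated), via α,β-unsaturated acylzirconocene chloride 9 (not isolated)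
Conditions: Cp2Zr(H)Cl (1.2 equiv), THF, rt, 30 min; CO (1 atm), rt, 2 h; Ar purge; then 7 (0.8 equiv), Pd(PPh3)4 (5 mol %), CuI (10 mol %), THF, 50 °C
Reagents that add atoms: carbon monoxide, [C-]#[O+]
Why: Proposed new method: syn hydrozirconation puts zirconium on the terminal alkyne carbon and fixes the E alkene (8), CO inserts into the Zr–C bond with retention to give acylzirconocene chloride 9 (a cinnamoyl anion donor), and the acyl group is passed via CuI to the aryl–Pd–I species from oxidative addition of 7 to zerovalent palladium, reductive elimination from the divalent aryl(acyl)palladium giving the ketone; the closest known reaction type is the palladium- or copper-catalysed nucleophilic acylation of allylic halides, benzylic halides and diaryliodonium salts by acylzirconocene chlorides, extended here to an enoyl zirconocene and an electron-rich ortho-alkoxy aryl iodide.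

**Step 6**
Reactants: 10 (E)-1-[2,4-bis(methoxymethoxy)phenyl]-3-[4-(methoxymethoxy)-3,5-bis(3-methylbut-2-en-1-yl)phenyl]prop-2-en-1-one
Product: 11 (E)-1-(2,4-dihydroxyphenyl)-3-[4-hydroxy-3,5-bis(3-methylbut-2-en-1-yl)phenyl]prop-2-en-1-one (target)
Conditions: 3 M aq HCl, MeOH–THF (3:1), 45 °C, 3 h
Reagents that add atoms: none
Why: Acid-catalysed acetal solvolysis (transacetalisation of the three aryl MOM ethers to dimethoxymethane in methanol) frees the phenols at a temperature too low for chroman formation from the ortho-prenyl phenol, and the E enone, the thermodynamic isomer, is retained.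

**Compound list**
1 | 4-hydroxybenzaldehyde | O=Cc1ccc(O)cc1 | starting material
2 | prenyl bromide (1-bromo-3-methylbut-2-ene) | CC(C)=CCBr | starting material
3 | 4-hydroxy-3,5-bis(3-methylbut-2-en-1-yl)benzaldehyde | CC(C)=CCc1cc(C=O)cc(CC=C(C)C)c1O | intermediate
4 | 4-(methoxymethoxy)-3,5-bis(3-methylbut-2-en-1-yl)benzaldehyde | COCOc1c(CC=C(C)C)cc(C=O)cc1CC=C(C)C | intermediate
5 | 5-ethynyl-2-(methoxymethoxy)-1,3-bis(3-methylbut-2-en-1-yl)benzene | COCOc1c(CC=C(C)C)cc(C#C)cc1CC=C(C)C | intermediate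
6 | 4-iodoresorcinol (4-iodobenzene-1,3-diol) | Oc1ccc(I)c(O)c1 | starting material
7 | 1-iodo-2,4-bis(methoxymethoxy)benzene | COCOc1ccc(I)c(OCOC)c1 | intermediate
8 | chlorobis(η5-cyclopentadienyl)[(E)-2-[4-(methoxymethoxy)-3,5-bis(3-methylbut-2-en-1-yl)phenyl]ethenyl]zirconium (not isolated) | COCOc1c(CC=C(C)C)cc(/C=C/[Zr+2]Cl)cc1CC=C(C)C.c1cc[cH-]c1.c1cc[cH-]c1 | intermediate
9 | chlorobis(η5-cyclopentadienyl)[(E)-3-[4-(methoxymethoxy)-3,5-bis(3-methylbut-2-en-1-yl)phenyl]prop-2-enoyl]zirconium (not isolated) | COCOc1c(CC=C(C)C)cc(/C=C/C(=O)[Zr+2]Cl)cc1CC=C(C)C.c1cc[cH-]c1.c1cc[cH-]c1 | intermediate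
10 | (E)-1-[2,4-bis(methoxymethoxy)phenyl]-3-[4-(methoxymethoxy)-3,5-bis(3-methylbut-2-en-1-yl)phenyl]prop-2-en-1-one | COCOc1ccc(C(=O)/C=C/c2cc(CC=C(C)C)c(OCOC)c(CC=C(C)C)c2)c(OCOC)c1 | intermediate
11 | (E)-1-(2,4-dihydroxyphenyl)-3-[4-hydroxy-3,5-bis(3-methylbut-2-en-1-yl)phenyl]prop-2-en-1-one | CC(C)=CCc1cc(/C=C/C(=O)c2ccc(O)cc2O)cc(CC=C(C)C)c1O | target

**Count**
Total steps: 6. Longest linear sequence: 5 (steps 1, 2, 3, 5, 6); step 4 is the one-step side branch.

**Three steps most likely to fail, with fallbacks**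

Step 5 is the main risk. Acyl transfer from zirconium to a hindered, electron-rich aryl–palladium species may be slow, and the enoyl zirconocene can also react as a Michael acceptor or lose CO. The fallback sets out from 5 and 7 and comes back at 10. Alkyne 5 is hydroborated with pinacolborane (Cp2Zr(H)Cl 10 mol %, Et3N, 60 °C) to 2-[(E)-2-[4-(methoxymethoxy)-3,5-bis(3-methylbut-2-en-1-yl)phenyl]ethenyl]-4,4,5,5-tetramethyl-1,3,2-dioxaborolane F1. F1 is then joined to 7 by a carbonylative Suzuki–Miyaura coupling (CO 1 atm, PdCl2(dppf), K2CO3, anisole, 80 °C). Here the acyl group is built on palladium from 7 and CO, and the alkenyl group arrives as the nucleophile, giving 10.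

Step 1 is the second risk. The double C-prenylation competes with mono-prenylation and O-prenylation, and the diprenyl aldehyde is usually the minor product (about 10–25 %) even with recycling. The fallback sets out from 1 and comes back at 4, so step 2 is skipped. Aldehyde 1 is dibrominated (Br2, AcOH, rt) to 3,5-dibromo-4-hydroxybenzaldehyde F2. This is protected (NaH, MOMCl, DMF) as 3,5-dibromo-4-(methoxymethoxy)benzaldehyde F3. A double Stille coupling with tributyl(3-methylbut-2-en-1-yl)stannane (Pd(PPh3)4, DMF, 100 °C) then places both prenyl groups and gives 4.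

Step 6 is the third risk. Acid can close the 2′-hydroxychalcone to the flavanone or the ortho-prenyl phenol to a chroman before the hindered ring B MOM ether is gone. The fallback replaces the acid-labile acetals by fluoride-labile silyl ethers; it sets out from 3 and 6 and comes back at 11.
- Phenol 3 is silylated (TBSCl, imidazole, DMF, 40 °C) to 4-[(tert-butyldimethylsilyl)oxy]-3,5-bis(3-methylbut-2-en-1-yl)benzaldehyde F4.
- F4 is homologated with lithiated TMSCHN2 (LiN(i-Pr)2, THF, −78 °C to rt, Colvin rearrangement) to tert-butyl[4-ethynyl-2,6-bis(3-methylbut-2-en-1-yl)phenoxy]dimethylsilane F5. This reagent is chosen because K2CO3 in MeOH would cleave the aryl silyl ether.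
- Diol 6 is silylated in the same way to 4-iodo-1,3-bis[(tert-butyldimethylsilyl)oxy]benzene F6.
- The step 5 sequence (Cp2Zr(H)Cl; CO; then F6, Pd(PPh3)4, CuI) takes F5 through the silyl-protected (E)-alkenylzirconocene chloride F7 and the silyl-protected acylzirconocene chloride F8 to (E)-1-[2,4-bis[(tert-butyldimethylsilyl)oxy]phenyl]-3-[4-[(tert-butyldimethylsilyl)oxy]-3,5-bis(3-methylbut-2-en-1-yl)phenyl]prop-2-en-1-one F9.
- Bu4NF buffered with AcOH (THF, 0 °C) removes all three silyl groups and gives 11.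

**Further compounds**
F1 | step 5 | 2-[(E)-2-[4-(methoxymethoxy)-3,5-bis(3-methylbut-2-en-1-yl)phenyl]ethenyl]-4,4,5,5-tetramethyl-1,3,2-dioxaborolane | COCOc1c(CC=C(C)C)cc(/C=C/B2OC(C)(C)C(C)(C)O2)cc1CC=C(C)C
F2 | step 1 | 3,5-dibromo-4-hydroxybenzaldehyde | O=Cc1cc(Br)c(O)c(Br)c1
F3 | step 1 | 3,5-dibromo-4-(methoxymethoxy)benzaldehyde | COCOc1c(Br)cc(C=O)cc1Br
F4 | step 6 | 4-[(tert-butyldimethylsilyl)oxy]-3,5-bis(3-methylbut-2-en-1-yl)benzaldehyde | CC(C)=CCc1cc(C=O)cc(CC=C(C)C)c1O[Si](C)(C)C(C)(C)C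
F5 | step 6 | tert-butyl[4-ethynyl-2,6-bis(3-methylbut-2-en-1-yl)phenoxy]dimethylsilane | CC(C)=CCc1cc(C#C)cc(CC=C(C)C)c1O[Si](C)(C)C(C)(C)C
F6 | step 6 | 4-iodo-1,3-bis[(tert-butyldimethylsilyl)oxy]benzene | CC(C)(C)[Si](C)(C)Oc1ccc(I)c(O[Si](C)(C)C(C)(C)C)c1
F7 | step 6 | chlorobis(η5-cyclopentadienyl)[(E)-2-[4-[(tert-butyldimethylsilyl)oxy]-3,5-bis(3-methylbut-2-en-1-yl)phenyl]ethenyl]zirconium | CC(C)=CCc1cc(/C=C/[Zr+2]Cl)cc(CC=C(C)C)c1O[Si](C)(C)C(C)(C)C.c1cc[cH-]c1.c1cc[cH-]c1
F8 | step 6 | chlorobis(η5-cyclopentadienyl)[(E)-3-[4-[(tert-butyldimethylsilyl)oxy]-3,5-bis(3-methylbut-2-en-1-yl)phenyl]prop-2-enoyl]zirconium | CC(C)=CCc1cc(/C=C/C(=O)[Zr+2]Cl)cc(CC=C(C)C)c1O[Si](C)(C)C(C)(C)C.c1cc[cH-]c1.c1cc[cH-]c1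
F9 | step 6 | (E)-1-[2,4-bis[(tert-butyldimethylsilyl)oxy]phenyl]-3-[4-[(tert-butyldimethylsilyl)oxy]-3,5-bis(3-methylbut-2-en-1-yl)phenyl]prop-2-en-1-one | CC(C)(C)[Si](C)(C)Oc1ccc(C(=O)/C=C/c2cc(CC=C(C)C)c(O[Si](C)(C)C(C)(C)C)c(CC=C(C)C)c2)c(O[Si](C)(C)C(C)(C)C)c1
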